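## Structural features

The target is an ether-linked biflavonoid: a (2S)-5,7-dihydroxyflavanone (rings A and C fused, ring B on C2) is joined through the para oxygen of its ring B to C3 of a 5,7,4'-trihydroxyflavone. The single stereocentre is flavanone C2. It is benzylic, bears the ring oxygen and lies β to the C4 ketone, so it has no stereogenic neighbour but is lost by retro-oxa-Michael opening to a chalcone once base meets the free 5-hydroxy ketone. Five phenols are present, two of them chelated to a peri carbonyl group, and the flavanone ketone and the benzylic C2–O1 bond are both open to over-reduction. The main difficulty is the ether at flavonol C3: this oxygen sits on an enol carbon wedged between the C2 aryl group and the C4 carbonyl, and arylation of a 3-hydroxyflavone with an unactivated aryl partner is not dependable. The second difficulty is to create flavanone C2 late, enantioselectively and without base. The key step uses the fact that flavonol C3 has three different neighbours: the ether oxygen, C4 (bonded to ring A) and C2 (bonded to the 4-oxygenated phenyl ring). C3 can therefore be a carbene carbon next to the C2 carbonyl, which takes up a phenol oxygen and then an aldehyde carbon that becomes C4. Ring A of the flavonol is carried as a 2,4,6-trifluorophenyl group, which makes that aldehyde electrophilic and whose fluorines later close the O1–C8a bond and act as masked hydroxyls.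

## Logic of the disconnections

**15 to 14.** The five O–benzyl bonds are cut first. All phenols of both halves then carry one kind of protecting group and a single neutral hydrogenolysis ends the route. The demand on the forward step is that the flavanone ketone, the benzylic C2–O1 bond and the pyrone double bond survive, and that no base touches C2.

**14 to 9 and 13.** The bond between flavanone C2 and ring B is cut. It is the only bond at the stereocentre that divides the molecule into two halves, so the route becomes convergent and the stereocentre is made in the coupling itself. The gain is large: 9 holds the complete flavonol ether and 13 is a small achiral chromone. The forward step must transfer the aryl group to the Re face of C2 of a donor-substituted chromone, under conditions that do not reopen the product.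

**13 to 11 and 10.** The chromone is opened at O1–C2 and C2–C3, which removes a one-carbon unit (through the transient 12) and leaves a methyl ketone. Two O–benzyl bonds are then cut. The forward steps need selective double benzylation, leaving the chelated hydroxyl free for ring closure.

**9 to 8.** The C–B bond is traced back to a C–Br bond. Bromine is an inert placeholder through carbenoid, oxidation and substitution chemistry and is exchanged for boron only when needed. The forward step should deliver the free boronic acid, not an ester, because the base-free addition that follows needs it.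

**8 to 6 through 7.** The two aryl C–O bonds at C5 and C7 are replaced by C–F bonds, and the pyrone O1–C8a bond is cut to an enolate oxygen and an ortho C–F bond. This turns an electron-rich ring into an electron-poor one, which the key step requires. The forward steps need closure before exchange, and an alkoxide that substitutes the activated positions without opening the pyrone.

**6 to 5.** The C4 ketone is reduced in thought to the secondary alcohol, the direct product of an aldol-type addition. The forward oxidation must stop at the diketone and spare its doubly activated C–H.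

**5 to 2, 3 and 4.** Both bonds at the future flavonol C3 that do not lead to C2 are cut: C3–O and C3–C4. Three simple components result, none with a ring that must be made and none with a stereocentre that matters. The forward step must have the ylide or enol from 2 and 3 add to 4 faster than it is protonated.

**2 to 1.** The bond between the carbonyl carbon and the diazo carbon is cut, back to an acid chloride and a one-carbon diazo reagent. The forward step is a one-step acylation with a silylated diazomethane.

## Other disconnections considered

**Alternative 1:** The cut runs through C3–C4 and O1–C2 of the flavanone ring C at the flavan oxidation level. The partners are the styrene A1 (5,7-bis(benzyloxy)-2-[4-(benzyloxy)phenyl]-3-(4-vinylphenoxy)chromen-4-one, one vinylation away from 8) and the acetal phenol A2 (3,5-bis(benzyloxy)-2-(dimethoxymethyl)phenol). In the forward key step a chiral Brønsted acid would ionise A2 to an O-methyl oxocarbenium ortho-quinone methide. This would add across the vinyl group of A1 in a [4+2] fashion and give the (2S,4S)-4-methoxyflavan A3.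
- In its favour: ring C is closed and C2 is set in one organocatalytic operation, no boron reagent is needed, and the stereo-defining step uses no precious metal. On these points it is the equal of the chosen plan or better.
- Against it: enantiocontrol in intermolecular cycloadditions of such transient species with a monosubstituted, only moderately electron-rich styrene is less secure than in aryl–rhodium addition to a chromone. The two benzyloxy donors stabilise the cation and should lower its reactivity. A3 has the wrong oxidation state at C4, so two further operations (hydrolysis of the benzylic ether, then oxidation) are needed, under acid that can ionise C4 and threaten C2. A2 also takes more steps than 13.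
- Comparison: both plans are equally convergent and both need 8. From 8 the alternative needs about five operations against three in the chosen plan.

**Alternative 2:** The cut is through C2–C3 and O1–C2 of the flavonol pyrone. The ketone A4 (2-(4-bromophenoxy)-1-(2,4,6-trihydroxyphenyl)ethanone) would be heated with the anhydride A5 (4-(benzyloxy)benzoic anhydride) and its salt A6 (potassium 4-(benzyloxy)benzoate), then briefly with alkali. This Allan–Robinson condensation would give A7 (2-(4-benzyloxyphenyl)-3-(4-bromophenoxy)-5,7-dihydroxychromen-4-one), which dibenzylation would convert into 8.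
- In its favour: the reaction type is classical for 3-alkoxy- and 3-aryloxyflavones of the phloroglucinol series. Ring A carries its oxygens from the start, so no fluoride exchange, diazo compound or rhodium is needed. In predictability of the ring-forming event it is the equal of the chosen plan or better.
- Against it: the melt needs roughly 170–180 °C and several equivalents of A5, of which only one aroyl group ends in the product. A4 is not commercial and must first be made by C-acylation of a free triphenol. The chelated 5-hydroxyl of A7 is sluggish in the benzylation.
- Comparison: the step count to 8 is about the same as steps 1 to 4 of the chosen plan, so on economy of steps the two are equal. The alternative loses on conditions and material economy. It also shows no new way of using the three different bonds at C3, which the chosen key step forms two at a time under mild conditions.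

**Alternative 3:** The cut is through C2–C3 and O1–C8a of the flavanone, with ring A absent at the key stage. The aldehyde A8 (4-({5,7-bis(benzyloxy)-2-[4-(benzyloxy)phenyl]-4-oxochromen-3-yl}oxy)benzaldehyde) and the diene A9 ((E)-1-methoxy-3-(trimethylsilyloxy)buta-1,3-diene) would combine under Ti(OiPr)4 and a chiral octahydrobinaphthol. This hetero-Diels–Alder reaction would give, after loss of methanol, the (2S)-dihydropyranone A10.
- In its favour: catalytic asymmetric hetero-Diels–Alder reactions of aryl aldehydes with this diene are among the most dependable ways to a 2-aryl dihydropyranone. C2 is set without base and without a boron reagent. In security of enantiocontrol it is the equal of the chosen plan or better.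
- Against it: A10 has no ring A. A 5,7-dioxygenated benzene ring would have to be built on the C5=C6 enol ether bond (activation at C5, a second cycloaddition with a doubly oxygenated diene, aromatisation). Regiochemistry there is uncertain, and the conditions expose C2, β to the ketone and bonded to oxygen, to elimination.
- Comparison: the chosen plan brings ring A in complete with 13 and needs three steps after 8. The alternative needs a formylation, the cycloaddition and a multistep annulation, so it is clearly longer.

Key step: step 2

Remark on the chemistry: the 2S sense of step 8 is assigned by analogy with cyclic enones (aryl transfer to the Re face of chromone C2); the carbene carbon of 2 maps onto flavonol C3, its ketone carbon onto C2 and the aldehyde carbon of 4 onto C4, so the structures of 2 to 5 needed no change.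

## Route

Step 1
Reactants: 1 4-(benzyloxy)benzoyl chloride
Product: 2 2-diazo-1-[4-(benzyloxy)phenyl]ethanone
Conditions: TMSCHN2 (2 equiv, 2 M in hexanes), THF/MeCN 1:1, 0 °C → rt
Reagents that add atoms: (trimethylsilyl)diazomethane, C[Si](C)(C)C=[N+]=[N-]
Why: Acylation of the nucleophilic diazo carbon by the acid chloride, followed by chloride-induced loss of the silyl group (diazoketone synthesis of the Arndt–Eistert type, with the non-explosive silyl reagent in place of diazomethane); the benzyl ether is inert, and the reagent is handled in a hood because it is toxic by inhalation.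

Step 2
Reactants: 2 2-diazo-1-[4-(benzyloxy)phenyl]ethanone; 3 4-bromophenol; 4 2,4,6-trifluorobenzaldehyde
Product: 5 1-[4-(benzyloxy)phenyl]-2-(4-bromophenoxy)-3-hydroxy-3-(2,4,6-trifluorophenyl)propan-1-one (mixture of diastereomers)
Conditions: Rh2(OAc)4 (2 mol %), Zn(OTf)2 (10 mol %), 4 Å MS, CH2Cl2, 40 °C, 2 added over 3 h to 3 (1.5 equiv) and 4 (2 equiv)
Reagents that add atoms: none
Why: Rh2(OAc)4 converts 2 into an electrophilic rhodium carbenoid, which is captured by the hydroxyl oxygen of 3 to give a rhodium-associated oxonium ylide in equilibrium with the free enol of the aryloxy ketone. This nucleophile should add to the zinc-activated carbonyl group of 4 in an aldol-type step before it tautomerises (the formal 1,2-proton shift), so the former carbene carbon gains both the C–O bond (flavonol C3–O) and the C–C bond (flavonol C3–C4). The closest known reaction type is the dirhodium-catalysed three-component coupling of diazo carbonyl compounds, alcohols and electron-poor aldehydes by oxonium ylide trapping. No ring is closed. Two stereocentres (C2 and C3 of the propanone) arise without control as a syn/anti mixture, which does not matter because step 3 removes one and makes the other enolisable. The selectivity needed is chemoselectivity, trapping against proton transfer: the three fluorines make the aldehyde carbon of 4 strongly electrophilic while leaving its oxygen a poor partner for the carbenoid, Zn(OTf)2 activates it further, and slow addition of 2 to an excess of 3 and 4 keeps carbene dimerisation and insertion into the product hydroxyl low. The para bromine of 3 blocks and deactivates its ring against carbenoid attack on carbon, and the aryl bromide and benzyl ether are inert to Rh2(OAc)4.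

Step 3
Reactants: 5 1-[4-(benzyloxy)phenyl]-2-(4-bromophenoxy)-3-hydroxy-3-(2,4,6-trifluorophenyl)propan-1-one
Product: 6 1-[4-(benzyloxy)phenyl]-2-(4-bromophenoxy)-3-(2,4,6-trifluorophenyl)propane-1,3-dione
Conditions: Dess–Martin periodinane (1.1 equiv), CH2Cl2, 0 °C → rt
Reagents that add atoms: none
Why: Dess–Martin oxidation of the secondary benzylic alcohol to the ketone; one stereocentre disappears and the other becomes the acidic C2–H of a 1,3-diketone, so both diastereomers converge, and the oxidant is limited to a slight excess at low temperature so that this doubly activated position is not hydroxylated.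

Step 4
Reactants: 6 1-[4-(benzyloxy)phenyl]-2-(4-bromophenoxy)-3-(2,4,6-trifluorophenyl)propane-1,3-dione
Product: 8 5,7-bis(benzyloxy)-2-[4-(benzyloxy)phenyl]-3-(4-bromophenoxy)-4H-chromen-4-one, via 5,7-difluoroflavone 7 (not isolated)
Conditions: K2CO3 (1.5 equiv), DMF, 60 °C; then BnONa (3.5 equiv, from BnOH and NaH in THF), 0 → 50 °C
Reagents that add atoms: benzyl alcohol (used as sodium benzyloxide), OCc1ccccc1
Why: Two consecutive nucleophilic aromatic substitutions: carbonate generates the diketone enolate, whose oxygen on the C2 side displaces an ortho fluorine through a six-membered transition state (Meisenheimer intermediate stabilised by the ketone and the other fluorines), and the fluorines left at C5 and C7, ortho and para to the new pyrone carbonyl, are then exchanged by benzyloxide. The aryl bromide and the C3 aryl ether are not activated and should persist; the alkoxide is added only after closure so that it cannot occupy both ortho positions first.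

Step 5
Reactants: 8 5,7-bis(benzyloxy)-2-[4-(benzyloxy)phenyl]-3-(4-bromophenoxy)-4H-chromen-4-one
Product: 9 [4-({5,7-bis(benzyloxy)-2-[4-(benzyloxy)phenyl]-4-oxo-4H-chromen-3-yl}oxy)phenyl]boronic acid
Conditions: B2(OH)4 (2 equiv), PdCl(2'-aminobiphenyl-2-yl)(XPhos) (second-generation XPhos palladacycle, 2 mol %), XPhos (2-dicyclohexylphosphino-2',4',6'-triisopropylbiphenyl, 4 mol %), KOAc (3 equiv), EtOH/THF, 70 °C
Reagents that add atoms: tetrahydroxydiboron, OB(O)B(O)O
Why: Palladium-catalysed Miyaura borylation of the aryl bromide (oxidative addition, acetate-assisted transmetalation with the diboron reagent, reductive elimination); with tetrahydroxydiboron the free boronic acid should be obtained directly, as the base-free addition in step 8 requires, and the mild acetate base leaves the pyrone and the benzyl ethers untouched.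

Step 6
Reactants: 10 2',4',6'-trihydroxyacetophenone
Product: 11 1-[2,4-bis(benzyloxy)-6-hydroxyphenyl]ethanone
Conditions: BnBr (2.1 equiv), K2CO3 (2.2 equiv), acetone, reflux
Reagents that add atoms: benzyl bromide, BrCc1ccccc1
Why: Williamson ether synthesis; the 4-hydroxyl and one of the two equivalent ortho hydroxyls are alkylated, after which the remaining hydroxyl is locked in a hydrogen bond to the ketone and resists a third alkylation when the halide is limited to about two equivalents.

Step 7
Reactants: 11 1-[2,4-bis(benzyloxy)-6-hydroxyphenyl]ethanone
Product: 13 5,7-bis(benzyloxy)-4H-chromen-4-one, via enaminone 12 (not isolated)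
Conditions: Me2NCH(OMe)2, toluene, 95 °C; then AcOH, 80 °C
Reagents that add atoms: N,N-dimethylformamide dimethyl acetal, COC(OC)N(C)C
Why: Condensation of the methyl ketone with the formamide acetal gives the enaminone, and in warm acetic acid the phenol adds in an oxa-Michael fashion and dimethylamine is expelled to close the pyrone (enaminone route to 3-unsubstituted chromones); the benzyl ethers are stable to both stages.

Step 8
Reactants: 9 [4-({5,7-bis(benzyloxy)-2-[4-(benzyloxy)phenyl]-4-oxo-4H-chromen-3-yl}oxy)phenyl]boronic acid; 13 5,7-bis(benzyloxy)-4H-chromen-4-one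
Product: 14 (2S)-5,7-bis(benzyloxy)-2-[4-({5,7-bis(benzyloxy)-2-[4-(benzyloxy)phenyl]-4-oxo-4H-chromen-3-yl}oxy)phenyl]-2,3-dihydro-4H-chromen-4-one
Conditions: [Rh(OH)((S)-MeO-F12-BIPHEP)]2 (1.5 mol %; ligand = (S)-6,6'-dimethoxy-2,2'-bis[bis(3,4,5-trifluorophenyl)phosphino]-1,1'-biphenyl), 13 (2 equiv), CH2Cl2/H2O 10:1, 30 °C
Reagents that add atoms: none
Why: Rhodium-catalysed asymmetric conjugate addition of an arylboronic acid to a chromone (Hayashi–Miyaura reaction): transmetalation gives an aryl–rhodium species, the C2=C3 bond of 13 inserts with the aryl group delivered to the Re face of C2 as dictated by the (S)-bisphosphine (quadrant model of cyclic enones), and hydrolysis of the rhodium enolate releases the (2S)-flavanone. The electron-poor phosphine should make the catalyst active enough for the donor-substituted chromone near room temperature without added base, which keeps the product from opening to the chalcone; the tetrasubstituted pyrone double bond of 9 is not an acceptor.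

Step 9
Reactants: 14 (2S)-5,7-bis(benzyloxy)-2-[4-({5,7-bis(benzyloxy)-2-[4-(benzyloxy)phenyl]-4-oxo-4H-chromen-3-yl}oxy)phenyl]-2,3-dihydro-4H-chromen-4-one
Product: 15 (2S)-5,7-dihydroxy-2-(4-{[5,7-dihydroxy-2-(4-hydroxyphenyl)-4-oxo-4H-chromen-3-yl]oxy}phenyl)-2,3-dihydro-4H-chromen-4-one (CNP0144321.1)
Conditions: H2 (1 atm), 10% Pd/C, THF/MeOH, rt
Reagents that add atoms: none
Why: Hydrogenolysis of the five aryl benzyl ethers over palladium under neutral conditions; aryl benzyl ethers should cleave well before the flavanone ketone or the benzylic C2–O1 bond is reduced, the pyrone double bond is part of a vinylogous ester and is inert at 1 atm, and without base the C2 stereocentre is retained.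

## Compound list

1 | 4-(benzyloxy)benzoyl chloride | O=C(Cl)c1ccc(OCc2ccccc2)cc1 | starting material
2 | 2-diazo-1-[4-(benzyloxy)phenyl]ethanone | [N-]=[N+]=CC(=O)c1ccc(OCc2ccccc2)cc1 | intermediate
3 | 4-bromophenol | Oc1ccc(Br)cc1 | starting material
4 | 2,4,6-trifluorobenzaldehyde | O=Cc1c(F)cc(F)cc1F | starting material
5 | 1-[4-(benzyloxy)phenyl]-2-(4-bromophenoxy)-3-hydroxy-3-(2,4,6-trifluorophenyl)propan-1-one (diastereomer mixture, racemic) | O=C(c1ccc(OCc2ccccc2)cc1)C(Oc1ccc(Br)cc1)C(O)c1c(F)cc(F)cc1F | intermediate
6 | 1-[4-(benzyloxy)phenyl]-2-(4-bromophenoxy)-3-(2,4,6-trifluorophenyl)propane-1,3-dione | O=C(c1ccc(OCc2ccccc2)cc1)C(Oc1ccc(Br)cc1)C(=O)c1c(F)cc(F)cc1F | intermediate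
7 | 2-[4-(benzyloxy)phenyl]-3-(4-bromophenoxy)-5,7-difluoro-4H-chromen-4-one | O=c1c(Oc2ccc(Br)cc2)c(-c2ccc(OCc3ccccc3)cc2)oc2cc(F)cc(F)c12 | intermediate (not isolated)
8 | 5,7-bis(benzyloxy)-2-[4-(benzyloxy)phenyl]-3-(4-bromophenoxy)-4H-chromen-4-one | O=c1c(Oc2ccc(Br)cc2)c(-c2ccc(OCc3ccccc3)cc2)oc2cc(OCc3ccccc3)cc(OCc3ccccc3)c12 | intermediate
9 | [4-({5,7-bis(benzyloxy)-2-[4-(benzyloxy)phenyl]-4-oxo-4H-chromen-3-yl}oxy)phenyl]boronic acid | O=c1c(Oc2ccc(B(O)O)cc2)c(-c2ccc(OCc3ccccc3)cc2)oc2cc(OCc3ccccc3)cc(OCc3ccccc3)c12 | intermediate
10 | 2',4',6'-trihydroxyacetophenone | CC(=O)c1c(O)cc(O)cc1O | starting material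
11 | 1-[2,4-bis(benzyloxy)-6-hydroxyphenyl]ethanone | CC(=O)c1c(O)cc(OCc2ccccc2)cc1OCc1ccccc1 | intermediate
12 | (E)-1-[2,4-bis(benzyloxy)-6-hydroxyphenyl]-3-(dimethylamino)prop-2-en-1-one | CN(C)/C=C/C(=O)c1c(O)cc(OCc2ccccc2)cc1OCc1ccccc1 | intermediate (not isolated)
13 | 5,7-bis(benzyloxy)-4H-chromen-4-one | O=c1ccoc2cc(OCc3ccccc3)cc(OCc3ccccc3)c12 | intermediate
14 | (2S)-5,7-bis(benzyloxy)-2-[4-({5,7-bis(benzyloxy)-2-[4-(benzyloxy)phenyl]-4-oxo-4H-chromen-3-yl}oxy)phenyl]-2,3-dihydro-4H-chromen-4-one | O=C1C[C@@H](c2ccc(Oc3c(-c4ccc(OCc5ccccc5)cc4)oc4cc(OCc5ccccc5)cc(OCc5ccccc5)c4c3=O)cc2)Oc2cc(OCc3ccccc3)cc(OCc3ccccc3)c21 | intermediate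
15 | (2S)-5,7-dihydroxy-2-(4-{[5,7-dihydroxy-2-(4-hydroxyphenyl)-4-oxo-4H-chromen-3-yl]oxy}phenyl)-2,3-dihydro-4H-chromen-4-one | O=C1C[C@@H](c2ccc(Oc3c(-c4ccc(O)cc4)oc4cc(O)cc(O)c4c3=O)cc2)Oc2cc(O)cc(O)c21 | target

## Step count and least certain steps

Total step count: 9. Longest linear sequence: 7 steps (steps 1, 2, 3, 4, 5, 8 and 9); steps 6 and 7 form the short branch to 13.

**Step 2 (key step).**
- What may go wrong: proton transfer within the ylide or enol may outrun the aldol addition, so that plain O–H insertion dominates. A phenol-derived oxonium centre is more acidic than an alcohol-derived one, and 4 is less electrophilic than the nitro-substituted aldehydes usual in such couplings. Capture of the carbenoid by the aldehyde oxygen is a lesser risk.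
- Fallback: it sets out from 2 and 3. Rh2(OAc)4 in CH2Cl2 without aldehyde would give, by deliberate O–H insertion, 1-[4-(benzyloxy)phenyl]-2-(4-bromophenoxy)ethanone F1. Its lithium enolate (LiN(SiMe3)2, THF, −78 °C) would then be added to 4 in a directed aldol reaction. The fallback comes back to the route at 5. Insertion product formed as a by-product of step 2 itself can be fed into the same aldol step.

**Step 8.**
- What may go wrong: protodeboronation of 9 may outpace insertion, because the 5,7-dialkoxylated chromone is a sluggish acceptor and 9 is bulky and poorly soluble. Facial selectivity may also be poor or of the wrong sense, since the 2S assignment rests on analogy. For that reason 13 is used in excess and the antipodal ligand is kept at hand.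
- Fallback: it sets out from 8. Palladium-catalysed reductive carbonylation (Pd(OAc)2, 1,4-bis(diphenylphosphino)butane, N-formylsaccharin, Et3SiH, Na2CO3, DMF, 80 °C) would give 4-({5,7-bis(benzyloxy)-2-[4-(benzyloxy)phenyl]-4-oxo-4H-chromen-3-yl}oxy)benzaldehyde F4, which has the structure of A8. Claisen–Schmidt condensation of F4 with 11 (KOH, EtOH/THF, rt) would give the 2'-hydroxychalcone F5. Cyclisation with NaOAc in refluxing EtOH/THF would give the racemic flavanone F6, from which the 2S enantiomer would be taken by preparative chromatography on a chiral stationary phase. The fallback comes back to the route at 14.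

**Step 4.**
- What may go wrong: benzyloxide may attack C2 of the pyrone (ring opening and fragmentation), or the exchange at C5 may stall after C7 has been substituted, because the first benzyloxy group weakens the activation by the carbonyl.
- Fallback: it sets out from 7, isolated after the carbonate stage. Acetohydroxamic acid and K2CO3 in DMSO at 80 °C, a weakly basic hydroxide surrogate, would replace both fluorines and give 2-[4-(benzyloxy)phenyl]-3-(4-bromophenoxy)-5,7-dihydroxy-4H-chromen-4-one F3, which has the structure of A7. Benzylation (BnBr, K2CO3, DMF, 60 °C) then comes back to the route at 8.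

**Step 9.**
- What may go wrong: over-reduction (hydrogenolysis of the benzylic C2–O1 bond or reduction of the flavanone ketone) may set in while the last, chelated benzyl ethers are still being removed. The reaction may also stall as partly deprotected material falls out of solution.
- Fallback: it sets out from 14 and uses Lewis-acid dealkylation in place of hydrogenolysis: BCl3 with pentamethylbenzene as cation scavenger in CH2Cl2 at −78 °C. It arrives directly at 15 and makes no new compound.

## Further compounds

F1 | step 2 | 1-[4-(benzyloxy)phenyl]-2-(4-bromophenoxy)ethanone | O=C(COc1ccc(Br)cc1)c1ccc(OCc2ccccc2)cc1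
F4 | step 8 | 4-({5,7-bis(benzyloxy)-2-[4-(benzyloxy)phenyl]-4-oxo-4H-chromen-3-yl}oxy)benzaldehyde | O=Cc1ccc(Oc2c(-c3ccc(OCc4ccccc4)cc3)oc3cc(OCc4ccccc4)cc(OCc4ccccc4)c3c2=O)cc1
F5 | step 8 | (E)-1-[2,4-bis(benzyloxy)-6-hydroxyphenyl]-3-[4-({5,7-bis(benzyloxy)-2-[4-(benzyloxy)phenyl]-4-oxo-4H-chromen-3-yl}oxy)phenyl]prop-2-en-1-one | O=C(/C=C/c1ccc(Oc2c(-c3ccc(OCc4ccccc4)cc3)oc3cc(OCc4ccccc4)cc(OCc4ccccc4)c3c2=O)cc1)c1c(O)cc(OCc2ccccc2)cc1OCc1ccccc1
F6 | step 8 | racemic 5,7-bis(benzyloxy)-2-[4-({5,7-bis(benzyloxy)-2-[4-(benzyloxy)phenyl]-4-oxo-4H-chromen-3-yl}oxy)phenyl]-2,3-dihydro-4H-chromen-4-one | O=C1CC(c2ccc(Oc3c(-c4ccc(OCc5ccccc5)cc4)oc4cc(OCc5ccccc5)cc(OCc5ccccc5)c4c3=O)cc2)Oc2cc(OCc3ccccc3)cc(OCc3ccccc3)c21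
F3 | step 4 | 2-[4-(benzyloxy)phenyl]-3-(4-bromophenoxy)-5,7-dihydroxy-4H-chromen-4-one | O=c1c(Oc2ccc(Br)cc2)c(-c2ccc(OCc3ccccc3)cc2)oc2cc(O)cc(O)c12
F0 | step 9 | none | none
A1 | alternative 1 | 5,7-bis(benzyloxy)-2-[4-(benzyloxy)phenyl]-3-(4-vinylphenoxy)-4H-chromen-4-one | C=Cc1ccc(Oc2c(-c3ccc(OCc4ccccc4)cc3)oc3cc(OCc4ccccc4)cc(OCc4ccccc4)c3c2=O)cc1
A2 | alternative 1 | 3,5-bis(benzyloxy)-2-(dimethoxymethyl)phenol | COC(OC)c1c(O)cc(OCc2ccccc2)cc1OCc1ccccc1
A3 | alternative 1 | 5,7-bis(benzyloxy)-3-{4-[(2S,4S)-5,7-bis(benzyloxy)-4-methoxychroman-2-yl]phenoxy}-2-[4-(benzyloxy)phenyl]-4H-chromen-4-one | CO[C@H]1C[C@@H](c2ccc(Oc3c(-c4ccc(OCc5ccccc5)cc4)oc4cc(OCc5ccccc5)cc(OCc5ccccc5)c4c3=O)cc2)Oc2cc(OCc3ccccc3)cc(OCc3ccccc3)c21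
A4 | alternative 2 | 2-(4-bromophenoxy)-1-(2,4,6-trihydroxyphenyl)ethanone | O=C(COc1ccc(Br)cc1)c1c(O)cc(O)cc1O
A5 | alternative 2 | 4-(benzyloxy)benzoic anhydride | O=C(OC(=O)c1ccc(OCc2ccccc2)cc1)c1ccc(OCc2ccccc2)cc1
A6 | alternative 2 | potassium 4-(benzyloxy)benzoate | [K+].[O-]C(=O)c1ccc(OCc2ccccc2)cc1
A7 | alternative 2 | 2-(4-benzyloxyphenyl)-3-(4-bromophenoxy)-5,7-dihydroxychromen-4-one | O=c1c(Oc2ccc(Br)cc2)c(-c2ccc(OCc3ccccc3)cc2)oc2cc(O)cc(O)c12
A8 | alternative 3 | 4-({5,7-bis(benzyloxy)-2-[4-(benzyloxy)phenyl]-4-oxo-4H-chromen-3-yl}oxy)benzaldehyde | O=Cc1ccc(Oc2c(-c3ccc(OCc4ccccc4)cc3)oc3cc(OCc4ccccc4)cc(OCc4ccccc4)c3c2=O)cc1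
A9 | alternative 3 | (E)-1-methoxy-3-(trimethylsilyloxy)buta-1,3-diene | CO/C=C/C(=C)O[Si](C)(C)C
A10 | alternative 3 | (2S)-2-[4-({5,7-bis(benzyloxy)-2-[4-(benzyloxy)phenyl]-4-oxo-4H-chromen-3-yl}oxy)phenyl]-2,3-dihydro-4H-pyran-4-one | O=C1C[C@@H](c2ccc(Oc3c(-c4ccc(OCc5ccccc5)cc4)oc4cc(OCc5ccccc5)cc(OCc5ccccc5)c4c3=O)cc2)OC=C1
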